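**Strategy.** The route rests on disconnecting the upper interflavan bond C4–C8 together with the C2–C3 bond of the upper pyran ring. A (2S,3S)-2-aryl-2,3-dihydrobenzofuran-3-carbaldehyde, silylated at its formyl oxygen, should undergo a 1,2-shift of C2 to the formyl carbon. The furan ring thereby expands to the pyran ring, C3 becomes the carbinol carbon and C4 becomes a cation, which C8 of a benzylated procyanidin B2 traps. The step exploits that C4 is benzylic to ring A, which carries oxygen at C5, C7 and C8a, so this cation is strongly stabilised. The aldehyde comes from a (2S)-flavanone by oxidative ring contraction, the dimer from (−)-epicatechin.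

Key step: step 9

**Assumptions.** (a) (R)-t-BuPyOx is taken to deliver the (2S)-flavanone by analogy with cyclic enones; the antipodal ligand is used if the sense proves opposite. (b) (2S) in flavanone 10 and in the dihydrobenzofurans and (2R) in the flavans describe the same spatial arrangement at C2; only the CIP ranking changes. (c) The nucleophile used in excess in steps 4 and 9 is recovered by chromatography.

**Route**

Step 1
Reactants: 1 (−)-epicatechin
Product: 2 5,7,3',4'-tetra-O-benzyl-(−)-epicatechin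
Conditions: BnBr (4.4 equiv), K2CO3, DMF, 0 °C to rt
Reagents that add atoms: benzyl bromide, BrCc1ccccc1
Why: Williamson etherification of the four phenols under mild carbonate conditions, which leave the secondary 3-OH and both stereocentres untouched.

Step 2
Reactants: 2 5,7,3',4'-tetra-O-benzyl-(−)-epicatechin
Product: 3 3,5,7,3',4'-penta-O-benzyl-(−)-epicatechin
Conditions: NaH, BnBr, n-Bu4NI (cat.), DMF, 0 °C to rt
Reagents that add atoms: benzyl bromide, BrCc1ccccc1
Why: Williamson etherification of the secondary alkoxide, so that every oxygen carries the same hydrogenolysable group and no free hydroxyl can intercept the cations of steps 4 and 9.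

Step 3
Reactants: 3 3,5,7,3',4'-penta-O-benzyl-(−)-epicatechin
Product: 4 (2R,3R,4S)-3,5,7,3',4'-penta-O-benzyl-4-(2-ethoxyethoxy)epicatechin (4β ether)
Conditions: DDQ (2 equiv), 2-ethoxyethanol, CH2Cl2, rt
Reagents that add atoms: 2-ethoxyethanol, CCOCCO
Why: DDQ benzylic oxidation (hydride abstraction at C4 assisted by ring A) followed by capture of the cation by the alcohol anti to the α-oriented 2-aryl and 3-benzyloxy groups, which should give the 3,4-trans (4β) ether.

Step 4
Reactants: 4 (2R,3R,4S)-3,5,7,3',4'-penta-O-benzyl-4-(2-ethoxyethoxy)epicatechin; 3 3,5,7,3',4'-penta-O-benzyl-(−)-epicatechin (4 equiv)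
Product: 5 deca-O-benzyl procyanidin B2
Conditions: TMSOTf (0.2 equiv), CH2Cl2, −78 °C; Et3N quench
Reagents that add atoms: none
Why: Lewis-acid ionisation of the 4-ether to the flavan-4-yl cation and Friedel–Crafts alkylation at C8 of 3 anti to the 2-aryl and 3-benzyloxy groups should set the 4β (3,4-trans) interflavan bond, with excess 3 suppressing oligomerisation.

Step 5
Reactants: 6 1-[2,4-bis(benzyloxy)-6-hydroxyphenyl]ethanone
Product: 8 5,7-bis(benzyloxy)-4H-chromen-4-one, via enaminone 7 (not isolated)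
Conditions: Me2NCH(OMe)2, toluene, 95 °C; then TsOH·H2O (cat.), CH2Cl2, 40 °C
Reagents that add atoms: N,N-dimethylformamide dimethyl acetal, CN(C)C(OC)OC
Why: Enaminone formation at the acetyl group followed by acid-promoted oxa-Michael addition of the phenol and loss of dimethylamine is the standard chromone synthesis.

Step 6
Reactants: 8 5,7-bis(benzyloxy)-4H-chromen-4-one; 9 4-(benzyloxy)phenylboronic acid
Product: 10 (2S)-5,7-bis(benzyloxy)-2-[4-(benzyloxy)phenyl]chroman-4-one
Conditions: Pd(OCOCF3)2 (5 mol %), (R)-t-BuPyOx (6 mol %), NH4PF6 (30 mol %), H2O (5 equiv), ClCH2CH2Cl, 60 °C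
Reagents that add atoms: none
Why: Palladium-catalysed asymmetric conjugate addition of an arylboronic acid to a chromone, in which the chiral pyridine-oxazoline ligand selects the face of aryl transfer and so sets C2.

Step 7
Reactants: 10 (2S)-5,7-bis(benzyloxy)-2-[4-(benzyloxy)phenyl]chroman-4-one
Product: 12 methyl (2S,3S)-4,6-bis(benzyloxy)-2-[4-(benzyloxy)phenyl]-2,3-dihydrobenzofuran-3-carboxylate, via trimethyl orthoester 11 (not isolated)
Conditions: PhI(OAc)2 (1.2 equiv), HC(OMe)3, H2SO4 (cat.), 0 °C to rt; aqueous work-up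
Reagents that add atoms: trimethyl orthoformate, COC(OC)OC; water, O
Why: Hypervalent-iodine oxidative ring contraction of a flavanone, in which the enol ether is attacked by the iodane at C3 anti to the 2-aryl group and C4a then migrates from C4 to C3 with inversion as iodobenzene leaves, which should give the 2,3-trans ester with C2 untouched.

Step 8
Reactants: 12 methyl (2S,3S)-4,6-bis(benzyloxy)-2-[4-(benzyloxy)phenyl]-2,3-dihydrobenzofuran-3-carboxylate
Product: 13 (2S,3S)-4,6-bis(benzyloxy)-2-[4-(benzyloxy)phenyl]-2,3-dihydrobenzofuran-3-carbaldehyde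
Conditions: i-Bu2AlH (1.1 equiv), CH2Cl2, −78 °C; MeOH, then aqueous KNaC4H4O6
Reagents that add atoms: none
Why: Partial reduction of the methyl ester with i-Bu2AlH at low temperature stops at the tetrahedral aluminate, and the thermodynamically preferred trans arrangement at C3 is not endangered by enolisation.

Step 9
Reactants: 13 (2S,3S)-4,6-bis(benzyloxy)-2-[4-(benzyloxy)phenyl]-2,3-dihydrobenzofuran-3-carbaldehyde; 5 deca-O-benzyl procyanidin B2 (2 equiv)
Product: 17 5,7,4'-tri-O-benzylepiafzelechin-(4β→8)-penta-O-benzylepicatechin-(4β→8)-penta-O-benzylepicatechin, via silyloxycarbenium triflate 14 (not isolated), via flavan-4-yl cation 15 (not isolated), via trimethylsilyl ether 16 (not isolated)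
Conditions: TMSOTf (1.2 equiv), 4 Å MS, CH2Cl2 (0.01 M), slow addition of 13, −78 to −40 °C; Et3N; then 1 M HCl, THF, 0 °C
Reagents that add atoms: none
Why: Proposed new method: TMSOTf silylates the formyl oxygen of 13 to give 14, in which the C2–C3 σ bond of the dihydrobenzofuran is aligned with the C=O π* orbital and shifts to the formyl carbon, turning a localised silyloxycarbenium ion into the 2,4,6-trioxygenated benzylic cation 15, which C8 of the upper unit of 5 captures in a Friedel–Crafts alkylation; the closest known reaction types are the acid-promoted aldehyde–ketone (retro-pinacol) 1,2-shift and the Lewis-acid 4-arylation of flavan-4-yl cations generated from 4-alkoxyflavans. The pyran ring is not closed by cyclisation but arises from the furan ring by a 1,2-carbon shift (ring expansion by one atom), the formyl carbon being inserted between C2 and the benzylic carbon. C2 migrates with retention, so (2S) in 13 becomes (2R) in the flavan by the change in CIP ranking alone. C3 is set by the reacting rotamer: the silylated oxygen should lie syn to the C3–H bond of 13, turned away from ring A and its peri 4-benzyloxy group, which places OSiMe3 cis to the aryl group (3R) because aryl and formyl are trans in 13, and C4 is then set by attack of the arene anti to the 3-silyloxy and 2-aryl groups (β face, 4R) as in epicatechin-derived cations. The step needs migration of C2 and not of the aryl carbon (aryl migration would leave an unstabilised secondary cation), a shift faster than direct arene addition to the formyl carbon (favoured by high dilution and by the hindered C8 nucleophile) and C8 over C6 selectivity (the usual preference of benzylated flavan nucleophiles).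

Step 10
Reactants: 17 5,7,4'-tri-O-benzylepiafzelechin-(4β→8)-penta-O-benzylepicatechin-(4β→8)-penta-O-benzylepicatechin
Product: 18 epiafzelechin-(4β→8)-epicatechin-(4β→8)-epicatechin (CNP0158921.2)
Conditions: H2 (1 atm), 20% Pd(OH)2/C, THF/MeOH/H2O, rt; filtration, lyophilisation
Reagents that add atoms: none
Why: Catalytic hydrogenolysis should cleave all thirteen benzyl ethers (aryl and alkyl) under neutral conditions that leave the interflavan bonds and every stereocentre untouched.

**Compound list**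

1 | (−)-epicatechin, (2R,3R) | Oc1cc(O)c2c(c1)O[C@H](c1ccc(O)c(O)c1)[C@H](O)C2 | starting material
2 | 5,7,3',4'-tetra-O-benzyl-(−)-epicatechin | c1(OCc5ccccc5)cc(OCc5ccccc5)c2c(c1)O[C@H](c1ccc(OCc5ccccc5)c(OCc5ccccc5)c1)[C@H](O)C2 | intermediate
3 | 3,5,7,3',4'-penta-O-benzyl-(−)-epicatechin | c1(OCc5ccccc5)cc(OCc5ccccc5)c2c(c1)O[C@H](c1ccc(OCc5ccccc5)c(OCc5ccccc5)c1)[C@H](OCc5ccccc5)C2 | intermediate
4 | (2R,3R,4S)-3,5,7,3',4'-penta-O-benzyl-4-(2-ethoxyethoxy)epicatechin (4β, 3,4-trans) | c1(OCc5ccccc5)cc(OCc5ccccc5)c2c(c1)O[C@H](c1ccc(OCc5ccccc5)c(OCc5ccccc5)c1)[C@H](OCc5ccccc5)[C@H]2OCCOCC | intermediate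
5 | deca-O-benzyl procyanidin B2, penta-O-benzylepicatechin-(4β→8)-penta-O-benzylepicatechin | c1c(OCc5ccccc5)cc(OCc5ccccc5)c2c1O[C@H](c1ccc(OCc5ccccc5)c(OCc5ccccc5)c1)[C@H](OCc5ccccc5)[C@H]2c1c(OCc5ccccc5)cc(OCc5ccccc5)c2c1O[C@H](c1ccc(OCc5ccccc5)c(OCc5ccccc5)c1)[C@H](OCc5ccccc5)C2 | intermediate
6 | 1-[2,4-bis(benzyloxy)-6-hydroxyphenyl]ethanone | CC(=O)c1c(O)cc(OCc2ccccc2)cc1OCc1ccccc1 | starting material
7 | (E)-1-[2,4-bis(benzyloxy)-6-hydroxyphenyl]-3-(dimethylamino)prop-2-en-1-one | CN(C)/C=C/C(=O)c1c(O)cc(OCc2ccccc2)cc1OCc1ccccc1 | intermediate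
8 | 5,7-bis(benzyloxy)-4H-chromen-4-one | O=c1ccoc2cc(OCc3ccccc3)cc(OCc3ccccc3)c12 | intermediate
9 | 4-(benzyloxy)phenylboronic acid | OB(O)c1ccc(OCc2ccccc2)cc1 | starting material
10 | (2S)-5,7-bis(benzyloxy)-2-[4-(benzyloxy)phenyl]chroman-4-one | c1(OCc5ccccc5)cc(OCc5ccccc5)c2c(c1)O[C@H](c1ccc(OCc5ccccc5)cc1)CC2=O | intermediate
11 | (2S,3S)-4,6-bis(benzyloxy)-2-[4-(benzyloxy)phenyl]-3-(trimethoxymethyl)-2,3-dihydrobenzofuran | c1(OCc5ccccc5)cc(OCc5ccccc5)c2c(c1)O[C@H](c1ccc(OCc5ccccc5)cc1)[C@H]2C(OC)(OC)OC | intermediate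
12 | methyl (2S,3S)-4,6-bis(benzyloxy)-2-[4-(benzyloxy)phenyl]-2,3-dihydrobenzofuran-3-carboxylate (trans) | c1(OCc5ccccc5)cc(OCc5ccccc5)c2c(c1)O[C@H](c1ccc(OCc5ccccc5)cc1)[C@H]2C(=O)OC | intermediate
13 | (2S,3S)-4,6-bis(benzyloxy)-2-[4-(benzyloxy)phenyl]-2,3-dihydrobenzofuran-3-carbaldehyde (trans) | c1(OCc5ccccc5)cc(OCc5ccccc5)c2c(c1)O[C@H](c1ccc(OCc5ccccc5)cc1)[C@H]2C=O | intermediate
14 | O-trimethylsilyl oxocarbenium triflate of 13 | c1(OCc5ccccc5)cc(OCc5ccccc5)c2c(c1)O[C@H](c1ccc(OCc5ccccc5)cc1)[C@H]2C=[O+][Si](C)(C)C.[O-]S(=O)(=O)C(F)(F)F | intermediate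
15 | (2R,3R)-5,7-bis(benzyloxy)-2-[4-(benzyloxy)phenyl]-3-(trimethylsilyloxy)chroman-4-ylium triflate | c1(OCc5ccccc5)cc(OCc5ccccc5)c2c(c1)O[C@H](c1ccc(OCc5ccccc5)cc1)[C@H](O[Si](C)(C)C)[CH+]2.[O-]S(=O)(=O)C(F)(F)F | intermediate
16 | 3-O-trimethylsilyl ether of 17 (upper unit) | c1(OCc5ccccc5)cc(OCc5ccccc5)c2c(c1)O[C@H](c1ccc(OCc5ccccc5)cc1)[C@H](O[Si](C)(C)C)[C@H]2c1c(OCc5ccccc5)cc(OCc5ccccc5)c2c1O[C@H](c1ccc(OCc5ccccc5)c(OCc5ccccc5)c1)[C@H](OCc5ccccc5)[C@H]2c1c(OCc5ccccc5)cc(OCc5ccccc5)c2c1O[C@H](c1ccc(OCc5ccccc5)c(OCc5ccccc5)c1)[C@H](OCc5ccccc5)C2 | intermediate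
17 | 5,7,4'-tri-O-benzylepiafzelechin-(4β→8)-penta-O-benzylepicatechin-(4β→8)-penta-O-benzylepicatechin (upper 3-OH free) | c1(OCc5ccccc5)cc(OCc5ccccc5)c2c(c1)O[C@H](c1ccc(OCc5ccccc5)cc1)[C@H](O)[C@H]2c1c(OCc5ccccc5)cc(OCc5ccccc5)c2c1O[C@H](c1ccc(OCc5ccccc5)c(OCc5ccccc5)c1)[C@H](OCc5ccccc5)[C@H]2c1c(OCc5ccccc5)cc(OCc5ccccc5)c2c1O[C@H](c1ccc(OCc5ccccc5)c(OCc5ccccc5)c1)[C@H](OCc5ccccc5)C2 | intermediate
18 | epiafzelechin-(4β→8)-epicatechin-(4β→8)-epicatechin (CNP0158921.2) | Oc1ccc([C@H]2Oc3cc(O)cc(O)c3[C@H](c3c(O)cc(O)c4c3O[C@H](c3ccc(O)c(O)c3)[C@H](O)[C@H]4c3c(O)cc(O)c4c3O[C@H](c3ccc(O)c(O)c3)[C@H](O)C4)[C@H]2O)cc1 | target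

**Step count and risks**

Total step count: 10. Longest linear sequence: 6 steps (steps 5–10 from acetophenone 6; equally steps 1–4, 9, 10 from epicatechin 1).

Steps most likely to fail:

1. Step 9 (Proposed new method). The arene may add directly to the silylated formyl carbon before the 1,2-shift occurs. The formyl group may react through the other rotamer and give the 2,3-trans upper unit. Cation 15 may lose a proton to a silyl enol ether or alkylate ring A of a second molecule of 13. Fallback by known flavan chemistry, which keeps the six-membered ring of flavanone 10 throughout: it sets out from 10 and returns at 17. NaBH4 reduction should give the 2,4-cis flavan-4-ol F1. Acid-catalysed dehydration (TsOH, toluene) gives the flav-3-ene F2. Hydroboration–oxidation (BH3·SMe2, then H2O2/NaOH) anti to the 2-aryl group gives the 2,3-trans flavan-3-ol F3. Dess–Martin oxidation gives the flavan-3-one F4. Reduction with Li(s-Bu)3BH from the face opposite the aryl group gives 5,7,4'-tri-O-benzylepiafzelechin F5. DDQ with 2-ethoxyethanol gives the 4β-(2-ethoxyethoxy) ether F6, which is coupled with 5 under TMSOTf at −78 °C as in step 4 to reach 17.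

2. Step 7. Dehydrogenation to the flavone, migration of the 4-benzyloxyphenyl group instead of ring A (isoflavone formation), acid-induced opening of the flavanone with loss of configuration at C2, or oxidation of the electron-rich ring A may divert the oxidative rearrangement. Fallback by Wolff ring contraction, setting out from 10 and returning at 12. Trifluoroacetylation (LiN(SiMe3)2, THF, −78 °C; CF3CO2CH2CF3) gives the 3-trifluoroacetyl flavanone F7. Detrifluoroacetylative diazo transfer (MsN3, Et3N, H2O, MeCN) gives the 3-diazoflavanone F8. Photolysis (or PhCO2Ag, Et3N) in methanol lets C4a migrate to the carbene carbon and gives the ketene F9, which adds methanol to give mainly the cis ester F10. Equilibration with NaOMe in MeOH gives the trans ester 12.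

3. Step 6. Sluggish carbopalladation of the electron-rich 5,7-dialkoxychromone, protodeboronation of the electron-rich boronic acid, or an insufficient or reversed facial preference may compromise yield or configuration at C2. Fallback by kinetic resolution, setting out from 6 and returning at 10. Claisen–Schmidt condensation of 6 with 4-(benzyloxy)benzaldehyde (KOH, EtOH) gives the chalcone F11. Cyclisation (NaOAc, EtOH, reflux) gives the racemic flavanone F12. Asymmetric transfer hydrogenation with RuCl(p-cymene)[(R,R)-TsDPEN] (or its antipode, whichever consumes the (2R) enantiomer faster) in HCO2H/Et3N reduces that enantiomer to the cis flavan-4-ol F13 and leaves (2S)-10.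

Further compounds
F1 | step 9 | (2S,4S)-5,7-bis(benzyloxy)-2-[4-(benzyloxy)phenyl]chroman-4-ol | c1(OCc5ccccc5)cc(OCc5ccccc5)c2c(c1)O[C@H](c1ccc(OCc5ccccc5)cc1)C[C@@H]2O
F2 | step 9 | (2S)-5,7-bis(benzyloxy)-2-[4-(benzyloxy)phenyl]-2H-chromene | c1(OCc5ccccc5)cc(OCc5ccccc5)c2c(c1)O[C@H](c1ccc(OCc5ccccc5)cc1)C=C2
F3 | step 9 | (2R,3S)-5,7-bis(benzyloxy)-2-[4-(benzyloxy)phenyl]chroman-3-ol | c1(OCc5ccccc5)cc(OCc5ccccc5)c2c(c1)O[C@H](c1ccc(OCc5ccccc5)cc1)[C@@H](O)C2
F4 | step 9 | (2R)-5,7-bis(benzyloxy)-2-[4-(benzyloxy)phenyl]chroman-3-one | c1(OCc5ccccc5)cc(OCc5ccccc5)c2c(c1)O[C@H](c1ccc(OCc5ccccc5)cc1)C(=O)C2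
F5 | step 9 | 5,7,4'-tri-O-benzyl-(−)-epiafzelechin, (2R,3R) | c1(OCc5ccccc5)cc(OCc5ccccc5)c2c(c1)O[C@H](c1ccc(OCc5ccccc5)cc1)[C@H](O)C2
F6 | step 9 | (2R,3R,4S)-5,7,4'-tri-O-benzyl-4-(2-ethoxyethoxy)epiafzelechin | c1(OCc5ccccc5)cc(OCc5ccccc5)c2c(c1)O[C@H](c1ccc(OCc5ccccc5)cc1)[C@H](O)[C@H]2OCCOCC
F7 | step 7 | (2S)-5,7-bis(benzyloxy)-2-[4-(benzyloxy)phenyl]-3-(trifluoroacetyl)chroman-4-one | c1(OCc5ccccc5)cc(OCc5ccccc5)c2c(c1)O[C@H](c1ccc(OCc5ccccc5)cc1)C(C(=O)C(F)(F)F)C2=O
F8 | step 7 | (2R)-5,7-bis(benzyloxy)-2-[4-(benzyloxy)phenyl]-3-diazochroman-4-one | c1(OCc5ccccc5)cc(OCc5ccccc5)c2c(c1)O[C@H](c1ccc(OCc5ccccc5)cc1)C(=[N+]=[N-])C2=O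
F9 | step 7 | ketene from Wolff rearrangement, 4,6-bis(benzyloxy)-2-[4-(benzyloxy)phenyl]-3-(oxomethylidene)-2,3-dihydrobenzofuran | c1(OCc5ccccc5)cc(OCc5ccccc5)c2c(c1)O[C@H](c1ccc(OCc5ccccc5)cc1)C2=C=O
F10 | step 7 | methyl (2S,3R)-4,6-bis(benzyloxy)-2-[4-(benzyloxy)phenyl]-2,3-dihydrobenzofuran-3-carboxylate (cis) | c1(OCc5ccccc5)cc(OCc5ccccc5)c2c(c1)O[C@H](c1ccc(OCc5ccccc5)cc1)[C@@H]2C(=O)OC
F11 | step 6 | (E)-1-[2,4-bis(benzyloxy)-6-hydroxyphenyl]-3-[4-(benzyloxy)phenyl]prop-2-en-1-one | O=C(/C=C/c1ccc(OCc2ccccc2)cc1)c1c(O)cc(OCc2ccccc2)cc1OCc1ccccc1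
F12 | step 6 | racemic 5,7-bis(benzyloxy)-2-[4-(benzyloxy)phenyl]chroman-4-one | c1(OCc5ccccc5)cc(OCc5ccccc5)c2c(c1)OC(c1ccc(OCc5ccccc5)cc1)CC2=O
F13 | step 6 | (2R,4R)-5,7-bis(benzyloxy)-2-[4-(benzyloxy)phenyl]chroman-4-ol | c1(OCc5ccccc5)cc(OCc5ccccc5)c2c(c1)O[C@@H](c1ccc(OCc5ccccc5)cc1)C[C@H]2O
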